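Each reagent taken up stays on a product as one group, so a closed flask keeps a ledger: M + 2D + 3T, with M, D and T the mono adduct, bis adduct and triple product as fractions of the starting material charged, can reach the reagent ration q, the reagent charged per starting material charged. A is the free starting material, read the same way.

| flask | starting material | reagent | remark | time |
|---|---|---|---|---|
| Friday's | 20 mM | 34 mM | run made earlier |  |
| Monday's | 20 mM | 53 mM | run made earlier |  |
| flask | 20 mM | 24.0 mM |  | 1.0 h |

- Friday's (time / min: starting material / %, mono adduct / %, bis adduct / %): 8.00: 6, 28, 12; 15.0: 11, 26, 10; 20.0: 11, 21, 11; 30.0: 8, 23, 16; 40.0: 8, 21, 16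
- Monday's (time / min: starting material / %, mono adduct / %, bis adduct / %): 8.00: 5, 17, 16; 15.0: 3, 6, 8; 20.0: 2, 9, 9; 30.0: 5, 6, 5; 40.0: 1, 4, 5

(standard deviation of a reading: 2 percentage points)

- the starting material standing at 1.0 h, as a percentage of the starting material charged
- the mono adduct standing at 1.0 h, as a percentage of the starting material charged
- the bis adduct standing at 1.0 h, as a percentage of the starting material charged
- the triple product standing at 1.0 h, as a percentage of the starting material charged

- a reading or a percentage of mono adduct counts all its forms, free or not
- a reading of starting material is of its free form alone

This flask has q = 1.20, Friday's run 1.70. Friday's readings stand still within the scatter from 30.0 min to 40.0 min, so I assume uptake reached q there, and in this flask by the asked time. At 40.0 min Friday reads A 8%, M 21%, D 16%. If the unread rest were triple product, uptake would be 2.18 equivalents, more than Friday's q. The ledger instead gives, as estimates that carry the scatter of these readings, T 39.0% and a hidden share H of 16.0%, which I take for starting material that the free reading misses.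

Now I bracket T here. With less reagent than Friday, I expect M + 2D no smaller than Friday's, so I put the upper bound on T at 22.3%. Adding the balance A + H + M + D + T = 1 gives 2T = q − 1 + A + H − D. Taking A and H no smaller than Friday's and D no larger, I put the lower bound on T at 14.0%.

The forecast, reasoning that "Friday's plateau suggests the reaction stops once reagent runs out", gives A 13%, M 28%, D 16% and T 20%.

The flask gives A 9.54%, M 31.0%, D 13.8% and T 20.5%, so T lies below 22.3% and above 14.0%.

    starting material + reagent → mono adduct + released group (k = 0.350 M⁻¹ s⁻¹)
    reagent + mono adduct → bis adduct + released group (k = 1.10 M⁻¹ s⁻¹)
    reagent + bis adduct → triple product + released group (k = 0.410 M⁻¹ s⁻¹)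
    starting material + mono adduct ⇌ idle adduct, settled at all times (K = 2300 M⁻¹)

With the starting material and the time held, T in this flask has moved by 5 points at 21.2 mM and at 26.6 mM of reagent. In this flask reagent, the limiting reagent, stands at 0%, and the ledger comes to 1.20, which is q. A neighbouring flask with 50 mM of starting material has q = 0.480, and with reagent at 0% its ledger comes to 0.480.

(The readings are calculated on assumed constants, and the scatter is random.)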